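**Retrosynthetic overview**

1. The enol ether O–C10=C11 of the dibenzo[b,f]oxepine is the enol of a 10(11H)-ketone, a C,O-bis-nucleophile. The pyran carbons C1'H2–C2'H(O)–C3'(CH3)(O) carry the imprint of a (Z)-2,3-epoxy-1-iodide, and the C2'–O–C6' ether next to the C7' carbinol carbon carries the imprint of a second, 6',7'-epoxide. This pairing makes the key step possible.
2. Key disconnection: [3+3] annulation of dibenzoxepinone 8 with the C10 bis-epoxy iodide 18 (C11–C1' by enolate alkylation, O–C3' by epoxide opening), relayed in the same flask into the tetrahydropyran (C2'–O–C6').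
3. Last disconnection: the oxetane C5'–O bond, closed by displacement at C5' with inversion by the C7' hydroxyl.
4. Ring order: rings A and B and the oxepinone (SNAr, Stille prenylation, Pd α-arylation), then dihydropyran, then tetrahydropyran, then oxetane.
5. Stereocontrol: C5' from asymmetric methallylation of prenal, C6' from hydroxyl-directed epoxidation, C2'/C3' from Sharpless epoxidation of a (Z)-allylic alcohol whose geometry is fixed by ring-closing metathesis.

Key step: step 15

Remark on locants: the core is numbered as dibenzo[b,f]oxepine (C10 bears oxygen, C11 bears the side chain); the C10 terpenoid unit is numbered C1'–C8' as in nerol (C1' on C11, methyl groups on C3' and C7').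

**Route**

Step 1
Reactants: 1 2-bromo-5-methoxyphenol
Product: 2 2-bromo-4-iodo-5-methoxyphenol
Conditions: N-iodosuccinimide, MeCN, 0 → 23 °C
Reagents that add atoms: N-iodosuccinimide, O=C1CCC(=O)N1I
Why: Electrophilic aromatic iodination should go para to the free hydroxyl and ortho to the methoxy group, the only open activated site that is not flanked by two substituents.

Step 2
Reactants: 2 2-bromo-4-iodo-5-methoxyphenol; 3 1-(2-fluoro-4-methoxyphenyl)ethan-1-one
Product: 4 1-[2-(2-bromo-4-iodo-5-methoxyphenoxy)-4-methoxyphenyl]ethan-1-one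
Conditions: K2CO3, DMF, 110 °C
Reagents that add atoms: none
Why: Nucleophilic aromatic substitution (SNAr) of the fluoride ortho to the acetyl group by the phenoxide should give the diaryl ether, with the aryl iodide and bromide untouched.

Step 3
Reactants: 4 diaryl ether
Product: 5 1-[2-(2-bromo-5-hydroxy-4-iodophenoxy)-4-hydroxyphenyl]ethan-1-one
Conditions: BBr3, CH2Cl2, −78 → 23 °C; H2O
Reagents that add atoms: none
Why: Lewis-acid cleavage of both aryl methyl ethers (BBr3 demethylation) is placed here, before the acid-sensitive prenyl group exists.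

Step 4
Reactants: 5 diphenol
Product: 6 1-{2-[2-bromo-4-iodo-5-(triisopropylsilyloxy)phenoxy]-4-(triisopropylsilyloxy)phenyl}ethan-1-one
Conditions: i-Pr3SiCl, imidazole, DMF, 40 °C
Reagents that add atoms: chlorotriisopropylsilane, CC(C)[Si](Cl)(C(C)C)C(C)C
Why: Silylation of both phenols installs groups that should survive enolate chemistry and mild acid and can be removed at the end by fluoride.

Step 5
Reactants: 6 bis-silyl ether
Product: 7 1-{2-[2-bromo-4-(3-methylbut-2-en-1-yl)-5-(triisopropylsilyloxy)phenoxy]-4-(triisopropylsilyloxy)phenyl}ethan-1-one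
Conditions: Pd(PPh3)4 (5 mol %), DMF, 70 °C
Reagents that add atoms: tributyl(3-methylbut-2-en-1-yl)stannane, CC(C)=CC[Sn](CCCC)(CCCC)CCCC
Why: Stille coupling should occur only at the C–I bond, where oxidative addition to zerovalent palladium is much faster than at C–Br, and prenylstannanes normally transfer the linear prenyl group.

Step 6
Reactants: 7 prenylated bromo ketone
Product: 8 2-(3-methylbut-2-en-1-yl)-3,7-bis(triisopropylsilyloxy)dibenzo[b,f]oxepin-10(11H)-one
Conditions: Pd(OAc)2 (5 mol %), XPhos (10 mol %), K3PO4, toluene, 100 °C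
Reagents that add atoms: none
Why: Intramolecular palladium-catalysed α-arylation of the methyl ketone enolate (Buchwald–Hartwig type) should close the seven-membered ketone, and the mild phosphate base spares the silyl ethers.

Step 7
Reactants: 9 3-methylbut-2-enal
Product: 10 (4R)-2,6-dimethylhepta-1,5-dien-4-ol
Conditions: (R)-BINOL (10 mol %), Ti(OiPr)4 (10 mol %), 4 Å MS, CH2Cl2, −20 °C
Reagents that add atoms: tributyl(2-methylprop-2-en-1-yl)stannane, C=C(C)C[Sn](CCCC)(CCCC)CCCC
Why: Keck asymmetric allylation with the (R)-BINOL–titanium catalyst should deliver the methallyl group to the Re face of the enal and so set the R carbinol (the future C5').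

Step 8
Reactants: 10 dienol
Product: 11 (1R)-1-[(2S)-3,3-dimethyloxiran-2-yl]-3-methylbut-3-en-1-ol
Conditions: mCPBA (1.05 equiv), NaHCO3, CH2Cl2, 0 °C
Reagents that add atoms: 3-chloroperoxybenzoic acid, OOC(=O)c1cccc(Cl)c1
Why: Hydroxyl-directed peracid epoxidation of the trisubstituted allylic alkene should give the threo epoxy alcohol, because allylic 1,3-strain with the cis methyl fixes the carbinol conformation and the hydrogen-bonded peracid attacks the face syn to OH; the 1,1-disubstituted alkene reacts more slowly.

Step 9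
Reactants: 11 epoxy alcohol
Product: 12 (1R)-1-[(2S)-3,3-dimethyloxiran-2-yl]-3-methylbut-3-en-1-yl prop-2-enoate
Conditions: prop-2-enoyl chloride, i-Pr2NEt, DMAP (cat.), CH2Cl2, 0 °C
Reagents that add atoms: prop-2-enoyl chloride, C=CC(=O)Cl
Why: Acylation of the secondary alcohol under amine buffering should leave the epoxide intact and set up the diene for metathesis.

Step 10
Reactants: 12 acrylate
Product: 13 (6R)-6-[(2S)-3,3-dimethyloxiran-2-yl]-4-methyl-5,6-dihydro-2H-pyran-2-one
Conditions: second-generation Grubbs catalyst, RuCl2(=CHPh)(H2IMes)(PCy3) (5 mol %), CH2Cl2 (5 mM), 40 °C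
Reagents that add atoms: none
Why: Ring-closing metathesis of the acrylate with the 1,1-disubstituted alkene should give the six-membered unsaturated lactone, whose ring enforces the Z geometry of the future C2'=C3' bond.

Step 11
Reactants: 13 lactone
Product: 15 (2Z,5R,6S)-6,7-epoxy-3,7-dimethyloct-2-ene-1,5-diol, via lactol 14 (not isolated)
Conditions: i-Bu2AlH, CH2Cl2, −78 °C; MeOH; then NaBH4, CeCl3·7H2O, MeOH, −20 °C
Reagents that add atoms: none
Why: Partial reduction to the lactol and Luche-type 1,2-reduction of its ring-opened (Z)-enal form should give the (Z)-allylic diol without touching the epoxide.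

Step 12
Reactants: 15 (Z)-allylic diol
Product: 16 (2R,3S,5R,6S)-2,3:6,7-diepoxy-3,7-dimethyloctane-1,5-diol
Conditions: Ti(OiPr)4 (10 mol %), D-(−)-diethyl tartrate (12 mol %), t-BuOOH, 4 Å MS, CH2Cl2, −20 °C
Reagents that add atoms: tert-butyl hydroperoxide, CC(C)(C)OO
Why: Sharpless asymmetric epoxidation of the primary (Z)-allylic alcohol with the D-tartrate should give the (2R,3S) cis-epoxide under reagent control, as for nerol.

Step 13
Reactants: 16 bis-epoxy diol
Product: 17 (2S,3S,5R,6S)-2,3:6,7-diepoxy-1-iodo-3,7-dimethyloctan-5-ol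
Conditions: I2, PPh3, imidazole, CH2Cl2, 0 °C
Reagents that add atoms: iodine, II
Why: Appel-type iodination (Garegg–Samuelsson conditions) should convert the primary hydroxyl selectively, the hindered secondary one reacting far more slowly; C2 changes descriptor only because CH2I outranks C3.

Step 14
Reactants: 17 iodo alcohol
Product: 18 triethyl{[(2S,3S,5R,6S)-2,3:6,7-diepoxy-1-iodo-3,7-dimethyloctan-5-yl]oxy}silane
Conditions: Et3SiCl, imidazole, CH2Cl2, 0 → 23 °C
Reagents that add atoms: chlorotriethylsilane, CC[Si](Cl)(CC)CC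
Why: Silylation masks the C5 hydroxyl, which would otherwise attack the iodide or the epoxides under base, with a group that can later be removed without touching the aryl silyl ethers.

Step 15
Reactants: 8 dibenzoxepinone; 18 bis-epoxy iodide
Product: 21 pyrano-fused tertiary alcohol (2'R,3'R,5'R,6'R) with C10–O–C3' and C2'–O–C6' ether rings, via C11-alkylated ketone 19 (not isolated), via hydroxy dihydropyran 20 (not isolated)
Conditions: KOtBu (1.0 equiv), THF, −40 °C; 18, −40 → 0 °C; then CH2Cl2, (+)-camphor-10-sulfonic acid (0.3 equiv), 0 → 23 °C; Et3N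
Reagents that add atoms: none
Why: The potassium enolate of the α-aryl ketone is C-alkylated at the primary, epoxide-activated iodide (SN2; C- over O-alkylation as is usual for soft benzylic enolates with iodides), and acid then triggers an epoxide-opening relay: the carbonyl/enol oxygen on C10 opens the 2',3'-epoxide at its tertiary carbon C3' with loss of H-11, and the C2' hydroxyl thus released opens the 6',7'-epoxide at C6'. The closest known reaction types are the acid-mediated cyclisation of ortho-(2,3-epoxy-3-methylalkyl)phenols and 2-(epoxyalkyl)-1,3-dicarbonyl compounds to 3-hydroxy-2,2-dialkyl pyrans and the exo-selective hydroxy-epoxide cyclisations of polyether synthesis. The dihydropyran closes 6-endo-tet at the tertiary epoxide carbon and the tetrahydropyran closes 6-exo-tet at a secondary carbon. C3' (R) arises by inversion of the (3'S) epoxide carbon and C6' (R) by inversion of the (6'S) epoxide carbon, whereas C2' and C5' are carried unchanged from the Sharpless epoxide and the allylation, so the cis pyran–pyran fusion and the 2',6'-cis tetrahydropyran follow from the (Z)-epoxide geometry and the reagent-set absolute configurations. The step needs 6-endo over 5-exo in the first opening, which the cation-stabilising fully substituted C3' and the weakly nucleophilic, phenol-like oxygen under acid should secure, and 6-exo over 7-endo in the second, which the smaller ring and an alcohol attacking a secondary carbon should secure; the distal epoxide has no internal nucleophile until the first ring has formed. A strained bridged ketal from the C2' hydroxyl and C10 is disfavoured against the stilbene-conjugated enol ether.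

Step 16
Reactants: 21 triethylsilyl ether
Product: 22 5',7'-diol (2'R,3'R,5'R,6'R)
Conditions: HF·pyridine, pyridine, THF, 0 °C
Reagents that add atoms: none
Why: Buffered HF cleaves the alkyl triethylsilyl ether much faster than the hindered aryl triisopropylsilyl ethers, and the enol ether should tolerate the buffered medium.

Step 17
Reactants: 22 diol
Product: 24 bis(triisopropylsilyl) ether of the target (2'R,3'R,5'S,6'R), via C5' triflate 23 (not isolated)
Conditions: Tf2O (1.1 equiv), 2,6-di-tert-butyl-4-methylpyridine, CH2Cl2, −78 → 23 °C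
Reagents that add atoms: none
Why: Selective triflation of the secondary C5' hydroxyl and intramolecular SN2 displacement by the neutral tertiary hydroxyl (4-exo-tet Williamson-type oxetane closure, as used for taxane oxetanes) should invert C5' to S; a four-membered ring can only be cis-fused, and the absence of an alkoxide avoids Grob fragmentation.

Step 18
Reactants: 24 bis-silyl ether
Product: 25 CNP0102779.1 (target)
Conditions: Bu4NF, AcOH, THF, 0 °C
Reagents that add atoms: none
Why: Buffered fluoride desilylation of the two aryl silyl ethers should leave the oxetane, the enol ether and the prenyl group untouched.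

**Compound list**

1 | 2-bromo-5-methoxyphenol | COc1ccc(Br)c(O)c1 | starting material
2 | 2-bromo-4-iodo-5-methoxyphenol | COc1cc(O)c(Br)cc1I | intermediate
3 | 1-(2-fluoro-4-methoxyphenyl)ethan-1-one | CC(=O)c1ccc(OC)cc1F | starting material
4 | 1-[2-(2-bromo-4-iodo-5-methoxyphenoxy)-4-methoxyphenyl]ethan-1-one | CC(=O)c1ccc(OC)cc1Oc1cc(OC)c(I)cc1Br | intermediate
5 | 1-[2-(2-bromo-5-hydroxy-4-iodophenoxy)-4-hydroxyphenyl]ethan-1-one | CC(=O)c1ccc(O)cc1Oc1cc(O)c(I)cc1Br | intermediate
6 | 1-{2-[2-bromo-4-iodo-5-(triisopropylsilyloxy)phenoxy]-4-(triisopropylsilyloxy)phenyl}ethan-1-one | CC(=O)c1ccc(O[Si](C(C)C)(C(C)C)C(C)C)cc1Oc1cc(O[Si](C(C)C)(C(C)C)C(C)C)c(I)cc1Br | intermediate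
7 | 1-{2-[2-bromo-4-(3-methylbut-2-en-1-yl)-5-(triisopropylsilyloxy)phenoxy]-4-(triisopropylsilyloxy)phenyl}ethan-1-one | CC(=O)c1ccc(O[Si](C(C)C)(C(C)C)C(C)C)cc1Oc1cc(O[Si](C(C)C)(C(C)C)C(C)C)c(CC=C(C)C)cc1Br | intermediate
8 | 2-(3-methylbut-2-en-1-yl)-3,7-bis(triisopropylsilyloxy)dibenzo[b,f]oxepin-10(11H)-one | CC(C)=CCc1cc2CC(=O)c3ccc(O[Si](C(C)C)(C(C)C)C(C)C)cc3Oc2cc1O[Si](C(C)C)(C(C)C)C(C)C | intermediate
9 | 3-methylbut-2-enal | CC(C)=CC=O | starting material
10 | (4R)-2,6-dimethylhepta-1,5-dien-4-ol | C=C(C)C[C@@H](O)C=C(C)C | intermediate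
11 | (1R)-1-[(2S)-3,3-dimethyloxiran-2-yl]-3-methylbut-3-en-1-ol | C=C(C)C[C@@H](O)[C@@H]1OC1(C)C | intermediate
12 | (1R)-1-[(2S)-3,3-dimethyloxiran-2-yl]-3-methylbut-3-en-1-yl prop-2-enoate | C=C(C)C[C@@H](OC(=O)C=C)[C@@H]1OC1(C)C | intermediate
13 | (6R)-6-[(2S)-3,3-dimethyloxiran-2-yl]-4-methyl-5,6-dihydro-2H-pyran-2-one | O=C1C=C(C)C[C@@H](O1)[C@@H]2OC2(C)C | intermediate
14 | (6R)-6-[(2S)-3,3-dimethyloxiran-2-yl]-4-methyl-5,6-dihydro-2H-pyran-2-ol (lactol, anomers) | OC1C=C(C)C[C@@H](O1)[C@@H]2OC2(C)C | intermediate
15 | (2Z,5R,6S)-6,7-epoxy-3,7-dimethyloct-2-ene-1,5-diol | OC/C=C(/C)C[C@@H](O)[C@@H]1OC1(C)C | intermediate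
16 | (2R,3S,5R,6S)-2,3:6,7-diepoxy-3,7-dimethyloctane-1,5-diol | OC[C@H]1O[C@@]1(C)C[C@@H](O)[C@@H]2OC2(C)C | intermediate
17 | (2S,3S,5R,6S)-2,3:6,7-diepoxy-1-iodo-3,7-dimethyloctan-5-ol | IC[C@H]1O[C@@]1(C)C[C@@H](O)[C@@H]2OC2(C)C | intermediate
18 | triethyl{[(2S,3S,5R,6S)-2,3:6,7-diepoxy-1-iodo-3,7-dimethyloctan-5-yl]oxy}silane | IC[C@H]1O[C@@]1(C)C[C@@H](O[Si](CC)(CC)CC)[C@@H]2OC2(C)C | intermediate
19 | 11-[(2R,3S,5R,6S)-2,3:6,7-diepoxy-3,7-dimethyl-5-(triethylsilyloxy)octyl]-2-(3-methylbut-2-en-1-yl)-3,7-bis(triisopropylsilyloxy)dibenzo[b,f]oxepin-10(11H)-one (both C11 epimers) | CC(C)=CCc1cc2C(C[C@H]3O[C@@]3(C)C[C@@H](O[Si](CC)(CC)CC)[C@@H]3OC3(C)C)C(=O)c3ccc(O[Si](C(C)C)(C(C)C)C(C)C)cc3Oc2cc1O[Si](C(C)C)(C(C)C)C(C)C | intermediate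
20 | hydroxy dihydropyran: C10–O–C3' ether closed, C10=C11 enol ether, (2'R)-OH, (3'R), (5'R)-OSiEt3, (6'S)-6',7'-epoxide intact, both phenols as triisopropylsilyl ethers | CC(C)=CCc1cc2c(cc1O[Si](C(C)C)(C(C)C)C(C)C)Oc1cc(O[Si](C(C)C)(C(C)C)C(C)C)ccc1C1=C2C[C@@H](O)[C@@](C)(C[C@@H](O[Si](CC)(CC)CC)[C@@H]2OC2(C)C)O1 | intermediate
21 | pyrano-fused tertiary alcohol: as 20 but with the C2'–O–C6' tetrahydropyran closed; (2'R,3'R,5'R,6'R), 5'-OSiEt3, 2-hydroxypropan-2-yl (C7') on C6' | CC(C)=CCc1cc2c(cc1O[Si](C(C)C)(C(C)C)C(C)C)Oc1cc(O[Si](C(C)C)(C(C)C)C(C)C)ccc1C1=C2C[C@H]2O[C@@H](C(C)(C)O)[C@H](O[Si](CC)(CC)CC)C[C@@]2(C)O1 | intermediate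
22 | 5',7'-diol (2'R,3'R,5'R,6'R): 21 without the triethylsilyl group | CC(C)=CCc1cc2c(cc1O[Si](C(C)C)(C(C)C)C(C)C)Oc1cc(O[Si](C(C)C)(C(C)C)C(C)C)ccc1C1=C2C[C@H]2O[C@@H](C(C)(C)O)[C@H](O)C[C@@]2(C)O1 | intermediate
23 | C5' trifluoromethanesulfonate of 22 (2'R,3'R,5'R,6'R) | CC(C)=CCc1cc2c(cc1O[Si](C(C)C)(C(C)C)C(C)C)Oc1cc(O[Si](C(C)C)(C(C)C)C(C)C)ccc1C1=C2C[C@H]2O[C@@H](C(C)(C)O)[C@H](OS(=O)(=O)C(F)(F)F)C[C@@]2(C)O1 | intermediate
24 | 3,7-bis(triisopropylsilyl) ether of the target (2'R,3'R,5'S,6'R), oxetane closed | CC(C)=CCc1cc2c(cc1O[Si](C(C)C)(C(C)C)C(C)C)Oc1cc(O[Si](C(C)C)(C(C)C)C(C)C)ccc1C1=C2C[C@H]2O[C@@H]3[C@H](C[C@@]2(C)O1)OC3(C)C | intermediate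
25 | CNP0102779.1 (2'R,3'R,5'S,6'R) | CC(C)=CCc1cc2c(cc1O)Oc1cc(O)ccc1C1=C2C[C@H]2O[C@@H]3[C@H](C[C@@]2(C)O1)OC3(C)C | target

**Step count**

Total steps: 18. Longest linear sequence: 12 steps (steps 7–18, from 9); the core branch (steps 1–6) joins at step 15.

**Steps most likely to fail**

Step 15 (key step). The acid relay may lose regiocontrol: the distal 6',7'-epoxide may open at its tertiary carbon (7-endo) or rearrange once acid is present, and the first opening may leak into the 5-exo mode. The fallback sets out from 8 and 18 and splits the relay. After the same alkylation, only the first ring closure is run (pyridinium p-toluenesulfonate, CH2Cl2, −40 °C) and hydroxy dihydropyran 20 is isolated. The tetrahydropyran is then closed under basic instead of acidic activation (NaH, THF, 0 → 40 °C), where the C2' alkoxide can reach only the secondary C6' by SN2. This returns to the route at 21 and makes no compound outside the list (F0).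

Step 17. The C5' triflate is equatorial and anti-periplanar to the ring C6'–O bond, so the 4-exo-tet displacement has to pass through a twist conformer. Ring contraction by participation of the ring oxygen, elimination, or triflation of the tertiary hydroxyl may outrun the closure. The fallback sets out from 22 and uses a redox-condensation (Mitsunobu-type) cyclodehydration with PPh3 and diisopropyl azodicarboxylate in toluene at 80 °C. This activates the secondary hydroxyl as an oxyphosphonium ion, without a sulfonate that can ionise and without an alkoxide that can fragment. It returns to the route at 24 and makes no compound outside the list (F0).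

Step 6. Reductive elimination to the seven-membered ring may be slow, so that protodebromination, intermolecular arylation or aldol self-condensation of the methyl ketone compete. The fallback sets out from 7 and replaces palladium catalysis by a photostimulated radical-nucleophilic substitution (SRN1): KOtBu, liquid NH3, hν (350 nm), −33 °C. The ketone enolate adds intramolecularly to the aryl radical formed by electron transfer to the bromide. It returns to the route at 8 and makes no compound outside the list (F0).

**Further compounds**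

F0 | step 15 | none | none
F0 | step 17 | none | none
F0 | step 6 | none | none
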